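## The problem

The target is a neo-clerodane-type tetracycle. Clerodane numbering is used throughout: C1 is the furan-bearing CH, C2 the carbinol, C3=C4 the alkene, C5 the quaternary carbon carrying the lactone CH2 C19, C7 the acetoxy carbon, C8 the CH–CH3, C9 the quaternary carbon carrying methyl C20, C10 the ring-fusion CH, C11 the CH2 next to ketone C12, C13–C16 the furan with C16 on C1, and C18 the lactone carbonyl. Ring A is C1–C5 with C10, ring B is C5–C10, and ring C is the seven-membered ketone ring (C1, C10, C9, C11, C12, C13, C16); α is the face of C19 and C20, β the face of H-10.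

A synthesis has to build a trans-decalin with two quaternary carbons (C5, C9) flanking the fusion carbon C10, an 18,19-butenolide across C4–C5, and a furan fused to ring C and bonded directly to C1. There are seven stereocentres (C1, C2, C5, C7, C8, C9, C10). The vicinal pair C8/C9 can be set in an open chain and can then steer C5, C10, C1 and C2 through a chair-like ring B. C7 can be left to the end, because axial C19 and C20 block the α face of a C7 ketone and force hydride to give the axial 7α alcohol. The furan (and any vinylfuran on the way) will not tolerate strong acid or electrophilic oxidants, the γ-hydroxybutenolide and the acetate limit the use of base and hydride late on, and the two secondary hydroxyls at C2 and C7 must be told apart.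

The feature that makes the key step possible lies in ring A. The C2 oxygen and C19 on C5 are cis and 1,4 across a cyclohexene whose alkene C3=C4 carries carboxyl C18. That is exactly where the O–C(=O) bridge sits when an alkene adds across C3 and C6 of a 2-pyrone-4-carboxylate. The trans relation of the C1 furan and C9 on C10 is that of an (E)-furylalkene.

## Retrosynthesis

**Ring C (C12–C13).** Target 32 comes from its C2 silyl ether 31, and 31 from acid 29 by cutting the C12–C13 bond. Cutting C1–C16 instead would ask a furan α-anion to add to a hindered ring carbon with stereocontrol, and building the furan last leaves the seven-membered ring unsolved. The chosen cut uses the fact that the furan β-carbon C13 can be reached only intramolecularly by C12. In 29 the furan on C1 and the two-carbon arm on C9 are both equatorial and lie side by side. The forward reaction must acylate C13 without touching the free α-position C15, the acetate or the allylic silyl ether.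

**Functional-group adjustment (29 back to 24).** Acid 29 comes from aldehyde 28, alcohol 27 and bis-silyl ether acetate 26; 26 comes from mono-silyl ether 25 and diol 24. No skeletal bond is cut. The work is to tell the hydroxyls apart. C2–OH is equatorial and allylic and is silylated first. C7–OH is axial between C19 and C20 and is acetylated second. The primary C12 silyl ether is then removed in the presence of the secondary one and oxidised.

**Hydride stage (24 from 22).** Diol lactone 24 is traced to keto lactone ester 22. One reagent must reduce the C7 ketone from the β face and the bridged lactone carbonyl C19. The freed C19 alcohol then closes onto the C18 ester. This sets C7 and moves the lactone from C2–O–C19 to C19–O–C18; the precursor carries every other stereocentre already.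

**Key cut (22 from 21).** The C1–C2 and C5–C10 bonds are cut together, which opens rings A and B and removes four stereocentres. The precursor is pyrone triene 21, a flat 2-pyrone joined through a C7 ketone tether to an (E)-2-furylalkene. Cutting only one of these bonds (for example a Michael closure of ring B) would not deliver the C2 oxygen and C19 cis in the same event. The forward reaction must be an intramolecular inverse-demand Diels–Alder reaction that keeps CO2, with the tether exo and the furan endo.

**Fragment union (C6–C7).** Ketone 21 is cut between C6 and C7 into acid 12 (used as acid chloride 19) and methyl 3-methyl-2-pyrone-4-carboxylate 18 (used as dienolate 20). The methyl of 18 is γ to the C4 ester and therefore acidic. A cut at C5–C6 would need a ketone enolate to be coupled to a 3-halopyrone under basic conditions that a pyrone does not tolerate. All chirality stays in 12, and 18 is achiral.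

**C8–C9 by sigmatropy.** Acid 12 comes from propionate 9 of allylic alcohol 7 by cutting C8–C9 (Ireland–Claisen rearrangement). One step makes the quaternary C9, the adjacent C8 and the (E)-alkene. C12 is carried as a silyl ether rather than an ester. With an ester, the C11 protons would be the most acidic in 9 and their dienolate would expel the allylic carboxylate. The forward reaction needs the (Z)-silyl ketene acetal, because the alkene of 7 is E.

**Allylic alcohol.** Alcohol 7 comes from alkenyl iodide 6, which comes from propargylic alcohol 4, made from furfural 1 and silyloxybutyne 2. The cut at C1–C10 brings in the only external source of chirality (a catalytic alkynylation). Hydroxyl-directed hydroalumination then fixes the alkene geometry. A direct vinyl-metal addition would need a stereodefined trisubstituted vinyl halide and a less certain asymmetric step.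

**Pyrone.** Pyrone 18 comes from aldehyde diester 17 by enol lactonisation. Aldehyde 17 comes from allyl maleate 15, and 15 from dimethyl acetylenedicarboxylate 13 by carbocupration and allylation. The two alkyne carbons become pyrone C3 and C4 with both carboxyls already in place, which is why this source is preferred over degrading a more highly substituted pyrone.

## Roads not taken

**Alternative 1:** Enzymatic polyene cyclisation. The cut removes every ring A and ring B bond at once and leads back to geranylgeranyl diphosphate A1. A (−)-kolavenyl diphosphate synthase protonates the terminal alkene, closes both rings, runs two hydride and two methyl shifts and gives (−)-kolavenyl diphosphate A2.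
- Merits: one step from an achiral chain builds the decalin and C5, C8, C9 and C10 in the right absolute sense, without protecting groups. In step count to the bare decalin and in the certainty of absolute control it is better than the chosen plan, which needs ten steps and relies on a ligand plus chirality transfer.
- Weak points: A2 has C18 and C19 as methyls and no oxygen at C2, C7 or C12. The side chain must still become a 12-keto furan, and C16 must be bonded to the unactivated C1 methylene. That is six or more site-selective oxidations and one C–C bond at positions without handles, and it needs enzyme production.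
- Comparison: the chosen plan is longer to the decalin, but its key step also delivers the C1–furan bond, the C2 oxygen and C19 at the carboxyl level.

**Alternative 2:** Furan last by enynone cycloisomerisation. The cut opens the O–C15 bond and the C12–O bond and leads to 2-ethynyl cycloheptenone A3. AuCl3 (trivalent gold) activates the alkyne, the C16 ketone oxygen attacks C15 and methanol adds to C12, giving furan methyl ether A4.
- Merits: mild, catalytic and atom-economic. The furan is absent until the end, a real advantage over the chosen plan, where a furan must survive a strong amide base, heat, hydride and a Lewis acid.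
- Weak points: A3 already holds all three carbocycles and all seven stereocentres, so the step solves the easiest ring. C1 in A3 is α to the C16 ketone and can epimerise. A4 still needs its furfurylic C12 ether turned into the ketone beside an allylic silyl ether, an acetate and a butenolide.
- Comparison: the chosen plan carries a sensitive furan, but uses it three times: as the activating group of the dienophile, as the endo-directing group and as the nucleophile for ring C.

**Alternative 3:** Directed C–H lactonisation. The cut opens the C19–O bond and leads to acid A5 with a plain C5 methyl. Pd(OAc)2 (divalent palladium), a mono-protected amino acid ligand and a peroxide oxidant activate a C–H bond of that methyl under direction of the C18 carboxylate and give lactone A6.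
- Merits: the angular carbon is introduced as a simple methyl, so the decalin could come from classical annulation chemistry, and no bridged lactone or hydride step is needed. In that respect the precursor is simpler than 22.
- Weak points: the directing carboxylate sits on an sp2 carbon, so the palladacycle must include the alkene. Allylic C–H bonds and the alkene compete for the metal and the peroxide. A6 has no substituent at C1, no oxygen at C2 and no ring C, and offers no handle to add them.
- Comparison: the chosen plan obtains the C19 oxygen from the pyrone carbonyl and sets C1 and C2 in the same step; it pays with the hydride transposition of step 11.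

Key step: step 10

Assumption: the (R,R)-ProPhenol antipode is taken to give the (R)-carbinol 4; if the sense of induction proves opposite, the (S,S)-ligand is used, and the configuration is checked on 4 (MTPA esters) before going on.

## Steps

Step 1
Reactants: 1 furfural; 2 tert-butyl(but-3-yn-1-yloxy)dimethylsilane
Product: 4 (1R)-5-[(tert-butyldimethylsilyl)oxy]-1-(furan-2-yl)pent-2-yn-1-ol, via alkynylzinc 3 (not isolated)
Conditions: Me2Zn, (R,R)-ProPhenol (10 mol %), Ph3P=O (cat.), PhMe, 0 °C
Reagents that add atoms: none
Why: Catalytic asymmetric alkynylation of an aromatic aldehyde by an alkynylzinc made in situ; the dinuclear zinc–ProPhenol complex delivers the alkynyl group to one aldehyde face and sets C1 (R), the only stereocentre brought in from outside.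

Step 2
Reactants: 4 (1R)-5-[(tert-butyldimethylsilyl)oxy]-1-(furan-2-yl)pent-2-yn-1-ol
Product: 6 (1R,2Z)-5-[(tert-butyldimethylsilyl)oxy]-1-(furan-2-yl)-3-iodopent-2-en-1-ol, via alkenylalanate 5 (not isolated)
Conditions: NaAlH2(OCH2CH2OMe)2, THF, 0 → 23 °C; then I2, −78 °C
Reagents that add atoms: iodine, II
Why: Hydroxyl-directed trans-hydroalumination of a propargylic alcohol places aluminium on the distal carbon in a five-membered alkoxyalanate; iodinolysis with retention should give the (Z)-3-iodoallylic alcohol as one regio- and geometric isomer.

Step 3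
Reactants: 6 (1R,2Z)-5-[(tert-butyldimethylsilyl)oxy]-1-(furan-2-yl)-3-iodopent-2-en-1-ol
Product: 7 (1R,2E)-5-[(tert-butyldimethylsilyl)oxy]-1-(furan-2-yl)-3-methylpent-2-en-1-ol
Conditions: Me2CuLi (from MeLi and CuI, excess), Et2O, 0 °C
Reagents that add atoms: lithium dimethylcuprate Me2CuLi, [Li+].C[Cu-]C
Why: Cuprate substitution of an alkenyl iodide proceeds with retention, so the methyl ends up cis to C1 and the silyloxyethyl arm trans (E); the alkoxide formed first does not interfere.

Step 4
Reactants: 7 (1R,2E)-5-[(tert-butyldimethylsilyl)oxy]-1-(furan-2-yl)-3-methylpent-2-en-1-ol; 8 propionyl chloride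
Product: 9 (1R,2E)-5-[(tert-butyldimethylsilyl)oxy]-1-(furan-2-yl)-3-methylpent-2-en-1-yl propanoate
Conditions: pyridine, DMAP (cat.), CH2Cl2, −20 → 0 °C
Reagents that add atoms: none
Why: DMAP-catalysed acylation under cold, buffered conditions; the doubly activated (furyl and allyl) alcohol is kept away from acid so that it neither ionises nor undergoes 1,3-transposition.

Step 5
Reactants: 9 (1R,2E)-5-[(tert-butyldimethylsilyl)oxy]-1-(furan-2-yl)-3-methylpent-2-en-1-yl propanoate
Product: 12 (2S,3R,4E)-3-{2-[(tert-butyldimethylsilyl)oxy]ethyl}-5-(furan-2-yl)-2,3-dimethylpent-4-enoic acid, via silyl ketene acetal 10 (not isolated), via silyl ester 11 (not isolated)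
Conditions: LiN(iPr)2, THF–DMPU, −78 °C; Me3SiCl, Et3N; −78 → 50 °C; aqueous work-up at pH 4
Reagents that add atoms: none
Why: Ireland–Claisen rearrangement: enolisation in THF–DMPU gives the (Z)-silyl ketene acetal, which rearranges through a chair with the furyl group equatorial (an axial furyl would clash with the axial C9 methyl), so the (R)-carbinol is transferred to C9 (R) and C8 (S) and the new C1=C10 alkene is E.

Step 6
Reactants: 13 dimethyl acetylenedicarboxylate
Product: 15 dimethyl (2Z)-2-methyl-3-(prop-2-en-1-yl)but-2-enedioate, via vinylcopper 14 (not isolated)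
Conditions: MeMgBr, CuBr·SMe2, THF, −40 °C; 13, −78 °C; allyl bromide, −78 → 0 °C
Reagents that add atoms: methylmagnesium bromide MeMgBr, C[Mg]Br; allyl bromide, C=CCBr
Why: syn-Carbocupration of an acetylenedicarboxylate by a methylcopper reagent and capture of the alkenylcopper by an allylic halide is a standard route to 2,3-dialkylmaleates; no stereocentre is formed.

Step 7
Reactants: 15 dimethyl (2Z)-2-methyl-3-(prop-2-en-1-yl)but-2-enedioate
Product: 17 dimethyl (2Z)-2-methyl-3-(2-oxoethyl)but-2-enedioate, via ozonide 16 (not isolated)
Conditions: O3 (1 equiv), CH2Cl2, −78 °C; PPh3, −78 → 23 °C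
Reagents that add atoms: ozone, [O-][O+]=O
Why: Ozonolysis with reductive work-up; the terminal alkene reacts far faster than the tetrasubstituted alkene deactivated by two esters.

Step 8
Reactants: 17 dimethyl (2Z)-2-methyl-3-(2-oxoethyl)but-2-enedioate
Product: 18 methyl 3-methyl-2-oxo-2H-pyran-4-carboxylate
Conditions: TsOH·H2O (cat.), PhMe, 110 °C, 4 Å molecular sieves
Reagents that add atoms: none
Why: Acid-catalysed enol lactonisation, the aldehyde counterpart of isocoumarin formation from 2-(2-oxoalkyl)benzoates; the push–pull dienol equilibrates its C=C geometry through the conjugated enal tautomer, the enol oxygen reaches the ester on the methyl-bearing carbon, and loss of methanol to the pyrone makes the closure irreversible.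

Step 9
Reactants: 12 (2S,3R,4E)-3-{2-[(tert-butyldimethylsilyl)oxy]ethyl}-5-(furan-2-yl)-2,3-dimethylpent-4-enoic acid; 18 methyl 3-methyl-2-oxo-2H-pyran-4-carboxylate
Product: 21 methyl 3-[(3S,4R,5E)-4-{2-[(tert-butyldimethylsilyl)oxy]ethyl}-6-(furan-2-yl)-3,4-dimethyl-2-oxohex-5-en-1-yl]-2-oxo-2H-pyran-4-carboxylate, via acid chloride 19 (not isolated), via lithium dienolate 20 (not isolated)
Conditions: 12, 1-chloro-N,N,2-trimethylprop-1-enylamine, CH2Cl2, 0 °C; separately 18 (2.2 equiv), LiN(iPr)2 (2.2 equiv), THF, −78 °C; then 19, −78 °C; AcOH
Reagents that add atoms: none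
Why: Lateral (vinylogous) deprotonation of the 3-methyl group γ to the C4 ester gives a cross-conjugated dienolate that is C-acylated at the exocyclic carbon, as with 2-methylbenzoate and 6-alkyl-2-pyrone anions, because attack through the ring carbon would break the pyrone conjugation; a second equivalent of dienolate takes up the more acidic product as its C6 enolate, which also protects C8 from epimerisation.

Step 10
Reactants: 21 methyl 3-[(3S,4R,5E)-4-{2-[(tert-butyldimethylsilyl)oxy]ethyl}-6-(furan-2-yl)-3,4-dimethyl-2-oxohex-5-en-1-yl]-2-oxo-2H-pyran-4-carboxylate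
Product: 22 bridged cycloadduct: trans-fused decalin-7-one whose ring A is a 2-oxabicyclo[2.2.2]oct-5-en-3-one (lactone O on C2 and lactone C19=O on C5, both α; C3=C4 with CO2Me on C4), 1β-(furan-2-yl), H-10β, 8α-methyl, 9α-methyl, 9β-[2-(tert-butyldimethylsilyloxy)ethyl]
Conditions: PhMe (0.005 M), BHT (cat.), 100 °C, sealed tube
Reagents that add atoms: none
Why: Thermal, concerted but asynchronous inverse-electron-demand [4+2] cycloaddition in which the nucleophilic alkene carbon C10 (β to the furan) bonds to the electron-poor pyrone terminus C5 and C1 bonds to C2; the closest known reaction type is the intramolecular Diels–Alder reaction of ester-substituted 2-pyrones with tethered alkenes, which gives 2-oxabicyclo[2.2.2]oct-5-en-3-ones that keep CO2 under mild heating. Ring B closes through the four-atom tether C6–C9 between diene carbon C5 and dienophile carbon C10 in a chair-like array, and ring A is the new cyclohexene (C1, C2, C3=C4, C5, C10) held inside the bicyclooctene. C5 and C2 follow from suprafacial addition across the diene, so the O–C19(=O) bridge lies on one face and stores the cis relation of the C2 oxygen and C19. C1 and C10 come out trans because the (E)-alkene adds suprafacially. The trans ring fusion (C10 against C5) needs the tether exo and the furan endo: the C4 ester beside the tether clashes with quaternary C9 in the endo-tether array, and the furan gains secondary overlap under the diene. The absolute sense comes from C8 and C9, since the exo chair that leads to 22 has the C8 methyl equatorial and the C9 methyl axial, whereas addition to the other diene face would force the C8 methyl axial. High dilution and BHT are used to suppress intermolecular reaction and polymerisation of the vinylfuran.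

Step 11
Reactants: 22 bridged cycloadduct
Product: 24 diol lactone: 2α,7α-dihydroxy-18,19-olide (C18=O on C4, O–C19H2 on C5α), C3=C4, 1β-(furan-2-yl), H-10β, 8α-methyl, 9α-methyl, 9β-[2-(tert-butyldimethylsilyloxy)ethyl], via triol ester 23 (not isolated)
Conditions: LiBH4, THF, 0 → 23 °C; aqueous NH4Cl work-up
Reagents that add atoms: none
Why: Borohydride reduction: hydride attacks the C7 ketone from the open β (equatorial) face because axial C19 and C20 block the α face, giving the axial 7α alcohol; the strained bridged lactone is reduced (directly or after acyl transfer to the new C7 alkoxide) to C19–OH and C2–OH, and the C19 alcohol closes onto the neighbouring C18 methyl ester, which as a hindered conjugated ester should be reduced more slowly than ketone and lactone.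

Step 12
Reactants: 24 diol lactone
Product: 25 2α-tert-butyldimethylsilyl ether of 24 (7α-OH free)
Conditions: TBSCl, imidazole, DMF, 0 → 23 °C
Reagents that add atoms: tert-butyldimethylsilyl chloride, CC(C)(C)[Si](C)(C)Cl
Why: Silylation of the equatorial allylic C2 hydroxyl; the axial C7 hydroxyl is shielded by syn-axial C19 and C20 and should stay free.

Step 13
Reactants: 25 2α-silyl ether
Product: 26 7α-acetate of 25
Conditions: Ac2O, Et3N, DMAP, CH2Cl2, 40 °C
Reagents that add atoms: acetic anhydride, CC(=O)OC(C)=O
Why: DMAP-catalysed acetylation of the only free hydroxyl; the forcing conditions needed for the hindered axial alcohol are tolerated by lactone, silyl ethers and furan.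

Step 14
Reactants: 26 7α-acetate bis-silyl ether
Product: 27 primary alcohol: 26 with the C12 silyl ether removed (9β-CH2CH2OH), 2α-OTBS retained
Conditions: HF·pyridine, pyridine, THF, 0 °C
Reagents that add atoms: none
Why: Buffered fluoride cleaves a primary silyl ether much faster than a secondary one, which is flanked here by the C1 furyl carbon.

Step 15
Reactants: 27 primary alcohol
Product: 28 aldehyde (9β-CH2CHO)
Conditions: DMP (1,1,1-triacetoxy-1,2-benziodoxol-3(1H)-one), pyridine, CH2Cl2, 23 °C
Reagents that add atoms: none
Why: Periodinane oxidation under buffered, near-neutral conditions; C11 is attached to quaternary C9, so no stereocentre is at risk.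

Step 16
Reactants: 28 aldehyde
Product: 29 carboxylic acid (9β-CH2CO2H; C12 acid)
Conditions: NaClO2, NaH2PO4, 2-methylbut-2-ene, t-BuOH–H2O, 0 → 23 °C
Reagents that add atoms: sodium chlorite NaClO2, [Na+].[O-]Cl=O
Why: Pinnick oxidation; the large excess of 2-methylbut-2-ene takes up the hypochlorous acid so that the furan and the alkene are not chlorinated.

Step 17
Reactants: 29 carboxylic acid
Product: 31 tetracyclic ketone: ring C closed (C12 ketone bonded to furan C13), 7α-OAc, 2α-OTBS, via acid chloride 30 (not isolated)
Conditions: 1-chloro-N,N,2-trimethylprop-1-enylamine, CH2Cl2, 0 °C; then SnCl4, CH2Cl2 (0.002 M), −78 → −20 °C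
Reagents that add atoms: none
Why: Intramolecular Friedel–Crafts acylation of a 2-alkylfuran at its β-carbon, known for furylalkanoic acid chlorides forming six- and seven-membered ketones; the equatorial furan on C1 and the equatorial arm on C9 lie parallel, and high dilution disfavours intermolecular attack at the free α-position C15.

Step 18
Reactants: 31 tetracyclic ketone silyl ether
Product: 32 CNP0182929.1 (7α-acetoxy-2α-hydroxy-12-oxo-18,19-olide with the furan fused to ring C)
Conditions: HF·pyridine, THF, 23 °C
Reagents that add atoms: none
Why: Fluoride desilylation under mildly acidic conditions, which leave the acetate, the butenolide and the furyl ketone untouched and avoid base at the γ-hydroxybutenolide.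

## Compound list

1 | furfural | O=Cc1ccco1 | starting material
2 | tert-butyl(but-3-yn-1-yloxy)dimethylsilane | C#CCCO[Si](C)(C)C(C)(C)C | starting material
3 | methyl[4-(tert-butyldimethylsilyloxy)but-1-ynyl]zinc | C[Zn]C#CCCO[Si](C)(C)C(C)(C)C | intermediate (not isolated)
4 | (1R)-5-[(tert-butyldimethylsilyl)oxy]-1-(furan-2-yl)pent-2-yn-1-ol | O[C@@H](c1ccco1)C#CCCO[Si](C)(C)C(C)(C)C | intermediate
5 | sodium cyclic alkoxy(alkenyl)alanate from 4 (Al on C3 of the pentenyl chain, cis to C1) | [Na+].COCCO[Al-]1(OCCOC)O[C@@H](c2ccco2)C=C1CCO[Si](C)(C)C(C)(C)C | intermediate (not isolated)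
6 | (1R,2Z)-5-[(tert-butyldimethylsilyl)oxy]-1-(furan-2-yl)-3-iodopent-2-en-1-ol | O[C@@H](c1ccco1)/C=C(\I)CCO[Si](C)(C)C(C)(C)C | intermediate
7 | (1R,2E)-5-[(tert-butyldimethylsilyl)oxy]-1-(furan-2-yl)-3-methylpent-2-en-1-ol | O[C@@H](c1ccco1)/C=C(\C)CCO[Si](C)(C)C(C)(C)C | intermediate
8 | propionyl chloride | CCC(=O)Cl | starting material
9 | (1R,2E)-5-[(tert-butyldimethylsilyl)oxy]-1-(furan-2-yl)-3-methylpent-2-en-1-yl propanoate | CCC(=O)O[C@@H](c1ccco1)/C=C(\C)CCO[Si](C)(C)C(C)(C)C | intermediate
10 | (Z)-trimethylsilyl ketene acetal of 9 (methyl cis to OSiMe3) | C/C=C(\O[Si](C)(C)C)O[C@@H](c1ccco1)/C=C(\C)CCO[Si](C)(C)C(C)(C)C | intermediate (not isolated)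
11 | trimethylsilyl ester of acid 12 | C[Si](C)(C)OC(=O)[C@@H](C)[C@](C)(CCO[Si](C)(C)C(C)(C)C)/C=C/c1ccco1 | intermediate (not isolated)
12 | (2S,3R,4E)-3-{2-[(tert-butyldimethylsilyl)oxy]ethyl}-5-(furan-2-yl)-2,3-dimethylpent-4-enoic acid | OC(=O)[C@@H](C)[C@](C)(CCO[Si](C)(C)C(C)(C)C)/C=C/c1ccco1 | intermediate
13 | dimethyl acetylenedicarboxylate | COC(=O)C#CC(=O)OC | starting material
14 | dimethyl (2E)-2-cuprio-3-methylbut-2-enedioate (alkenylcopper, Cu cis to methyl) | COC(=O)/C(C)=C(/[Cu])C(=O)OC | intermediate (not isolated)
15 | dimethyl (2Z)-2-methyl-3-(prop-2-en-1-yl)but-2-enedioate | COC(=O)/C(C)=C(/CC=C)C(=O)OC | intermediate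
16 | ozonide (1,2,4-trioxolane) of the allyl group of 15 | COC(=O)/C(C)=C(/CC1OCOO1)C(=O)OC | intermediate (not isolated)
17 | dimethyl (2Z)-2-methyl-3-(2-oxoethyl)but-2-enedioate | COC(=O)/C(C)=C(/CC=O)C(=O)OC | intermediate
18 | methyl 3-methyl-2-oxo-2H-pyran-4-carboxylate | COC(=O)C1=C(C)C(=O)OC=C1 | intermediate
19 | (2S,3R,4E)-3-{2-[(tert-butyldimethylsilyl)oxy]ethyl}-5-(furan-2-yl)-2,3-dimethylpent-4-enoyl chloride | ClC(=O)[C@@H](C)[C@](C)(CCO[Si](C)(C)C(C)(C)C)/C=C/c1ccco1 | intermediate (not isolated)
20 | lithium dienolate of 18 (3-methylene, exocyclic ester enolate) | [Li]OC(OC)=C1C=COC(=O)C1=C | intermediate (not isolated)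
21 | methyl 3-[(3S,4R,5E)-4-{2-[(tert-butyldimethylsilyl)oxy]ethyl}-6-(furan-2-yl)-3,4-dimethyl-2-oxohex-5-en-1-yl]-2-oxo-2H-pyran-4-carboxylate (pyrone triene) | COC(=O)C1=C(CC(=O)[C@@H](C)[C@](C)(CCO[Si](C)(C)C(C)(C)C)/C=C/c2ccco2)C(=O)OC=C1 | intermediate
22 | bridged cycloadduct (7-ketone, C2–O–C19(=O)–C5 α-bridge, C3=C4–CO2Me, 1β-furyl, H-10β, 8α-Me, 9α-Me, 9β-CH2CH2OTBS) | O=C1C[C@@]23C(=O)O[C@@H](C=C2C(=O)OC)[C@@H](c4ccco4)[C@@H]3[C@@](C)(CCO[Si](C)(C)C(C)(C)C)[C@@H]1C | intermediate
23 | triol ester (2α-OH, 7α-OH, 5α-CH2OH, C4–CO2Me) | O[C@@H]1C[C@@]2(CO)C(C(=O)OC)=C[C@H](O)[C@@H](c3ccco3)[C@@H]2[C@@](C)(CCO[Si](C)(C)C(C)(C)C)[C@@H]1C | intermediate (not isolated)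
24 | diol lactone (2α,7α-diol, 18,19-olide, C12 OTBS) | O[C@@H]1C[C@@]23COC(=O)C2=C[C@H](O)[C@@H](c4ccco4)[C@@H]3[C@@](C)(CCO[Si](C)(C)C(C)(C)C)[C@@H]1C | intermediate
25 | 2α-OTBS, 7α-OH lactone | O[C@@H]1C[C@@]23COC(=O)C2=C[C@H](O[Si](C)(C)C(C)(C)C)[C@@H](c4ccco4)[C@@H]3[C@@](C)(CCO[Si](C)(C)C(C)(C)C)[C@@H]1C | intermediate
26 | 7α-acetate, 2α-OTBS, C12 OTBS lactone | CC(=O)O[C@@H]1C[C@@]23COC(=O)C2=C[C@H](O[Si](C)(C)C(C)(C)C)[C@@H](c4ccco4)[C@@H]3[C@@](C)(CCO[Si](C)(C)C(C)(C)C)[C@@H]1C | intermediate
27 | 7α-acetate, 2α-OTBS, C12 primary alcohol | CC(=O)O[C@@H]1C[C@@]23COC(=O)C2=C[C@H](O[Si](C)(C)C(C)(C)C)[C@@H](c4ccco4)[C@@H]3[C@@](C)(CCO)[C@@H]1C | intermediate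
28 | 7α-acetate, 2α-OTBS, C12 aldehyde | CC(=O)O[C@@H]1C[C@@]23COC(=O)C2=C[C@H](O[Si](C)(C)C(C)(C)C)[C@@H](c4ccco4)[C@@H]3[C@@](C)(CC=O)[C@@H]1C | intermediate
29 | 7α-acetate, 2α-OTBS, C12 carboxylic acid | CC(=O)O[C@@H]1C[C@@]23COC(=O)C2=C[C@H](O[Si](C)(C)C(C)(C)C)[C@@H](c4ccco4)[C@@H]3[C@@](C)(CC(=O)O)[C@@H]1C | intermediate
30 | C12 acid chloride of 29 | CC(=O)O[C@@H]1C[C@@]23COC(=O)C2=C[C@H](O[Si](C)(C)C(C)(C)C)[C@@H](c4ccco4)[C@@H]3[C@@](C)(CC(=O)Cl)[C@@H]1C | intermediate (not isolated)
31 | 2-O-TBS ether of the target (ring C closed) | CC(=O)O[C@@H]1C[C@@]23COC(=O)C2=C[C@H](O[Si](C)(C)C(C)(C)C)[C@H]2c4occc4C(=O)C[C@@](C)([C@@H]1C)[C@@H]23 | intermediate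
32 | CNP0182929.1 | CC(=O)O[C@@H]1C[C@@]23COC(=O)C2=C[C@H](O)[C@H]2c4occc4C(=O)C[C@@](C)([C@@H]1C)[C@@H]23 | target

## Step count and risks

Total: 18 steps. Longest linear sequence: 15 steps (steps 1–5 and 9–18); the pyrone branch is 3 steps (6–8).

**Step 10 (key step).** The tether-endo array (cis-fused adduct) or the second chair (other diene face) may compete, the doubly activated C6 methylene may enolise and lactonise onto C18, and the bridged lactone may lose CO2 if more heat is needed than planned. C8 is epimerisable in 21 and 22; its equatorial orientation in 22 is also the thermodynamic one, so only the face selection is critical. Fallback: ketone 21 is converted with 1,2-bis(trimethylsilyloxy)ethane and catalytic Me3SiOTf at −78 °C into the C7 dioxolane of the pyrone triene F3. The ketal removes the enolisable carbonyl and adds a geminal substituent effect to the tether, so the cycloaddition can be run colder. Heating F3 in toluene should give the dioxolane cycloadduct F4, and PPTS in wet acetone returns the route to 22.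

**Step 9 (fragment union).** The dienolate may react through oxygen or the ring carbon, the pyrone may self-condense under the amide base, and the hindered acid chloride may form a ketene and lose the C8 configuration. Fallback: pyrone 18 undergoes Wohl–Ziegler bromination (N-bromosuccinimide, AIBN, PhCF3, 80 °C) to methyl 3-(bromomethyl)-2-oxo-2H-pyran-4-carboxylate F1. Zinc insertion (Zn dust, LiCl, THF, 0 °C) gives the pyranylmethylzinc bromide F2, and a Negishi acylation with acid chloride 19 catalysed by Pd(PPh3)4 (zerovalent palladium) rejoins the route at 21 without any strong base.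

**Step 11 (hydride stage).** Over-reduction of the C18 ester or of the butenolide once formed, or incomplete reduction if the acyl group first migrates to the C7 alkoxide and gives a less reactive γ-lactone. Fallback: the strained lactone of 22 is opened with one equivalent of LiOH (THF–H2O, 0 °C) to the C19 hydroxy acid F5 (2α-OH free, C7 ketone and C18 ester intact). Isobutyl chloroformate and N-methylmorpholine at −15 °C give the mixed carbonic anhydride F6. NaBH4 then reduces only the anhydride carbonyl and the C7 ketone, giving triol ester 23, which lactonises to 24.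

**Step 17 (ring C closure).** Intermolecular acylation at the more nucleophilic furan α-position C15, acid-induced decomposition of the furan, or ionisation of the allylic C2 silyl ether by the Lewis acid. Fallback: aldehyde 28 is treated with Me2AlCl in CH2Cl2 at −78 °C so that furan C13 adds to the C12 aldehyde, giving the ring C furyl carbinol F7 (either C12 epimer). Oxidation with the periodinane DMP then gives ketone 31.

## Further compounds

F1 | step 9 | methyl 3-(bromomethyl)-2-oxo-2H-pyran-4-carboxylate | COC(=O)C1=C(CBr)C(=O)OC=C1
F2 | step 9 | [(4-methoxycarbonyl-2-oxo-2H-pyran-3-yl)methyl]zinc bromide | COC(=O)C1=C(C[Zn]Br)C(=O)OC=C1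
F3 | step 10 | C7 1,3-dioxolane of pyrone triene 21 | COC(=O)C1=C(CC3(OCCO3)[C@@H](C)[C@](C)(CCO[Si](C)(C)C(C)(C)C)/C=C/c2ccco2)C(=O)OC=C1
F4 | step 10 | C7 1,3-dioxolane of cycloadduct 22 | C15(OCCO5)C[C@@]23C(=O)O[C@@H](C=C2C(=O)OC)[C@@H](c4ccco4)[C@@H]3[C@@](C)(CCO[Si](C)(C)C(C)(C)C)[C@@H]1C
F5 | step 11 | C19 carboxylic acid with free 2α-OH from hydrolysis of 22 (C7 ketone, C18 methyl ester) | O=C1C[C@@]2(C(=O)O)C(C(=O)OC)=C[C@H](O)[C@@H](c3ccco3)[C@@H]2[C@@](C)(CCO[Si](C)(C)C(C)(C)C)[C@@H]1C
F6 | step 11 | isobutyl mixed carbonic anhydride of F5 | O=C1C[C@@]2(C(=O)OC(=O)OCC(C)C)C(C(=O)OC)=C[C@H](O)[C@@H](c3ccco3)[C@@H]2[C@@](C)(CCO[Si](C)(C)C(C)(C)C)[C@@H]1C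
F7 | step 17 | ring C carbinol (C12–OH, either epimer), 7α-OAc, 2α-OTBS | CC(=O)O[C@@H]1C[C@@]23COC(=O)C2=C[C@H](O[Si](C)(C)C(C)(C)C)[C@H]2c4occc4C(O)C[C@@](C)([C@@H]1C)[C@@H]23
A1 | alternative 1 | geranylgeranyl diphosphate | CC(C)=CCC/C(C)=C/CC/C(C)=C/CC/C(C)=C/COP(=O)(O)OP(=O)(O)O
A2 | alternative 1 | (−)-kolavenyl diphosphate | C1C[C@@]2(C)C(C)=CCC[C@@H]2[C@@](C)(CC/C(C)=C/COP(=O)(O)OP(=O)(O)O)[C@@H]1C
A3 | alternative 2 | 2-ethynyl cycloheptenone precursor (C16 ketone, C12=C13 alkene, C13 ethynyl, C2 silyl ether) | CC(=O)O[C@@H]1C[C@@]23COC(=O)C2=C[C@H](O[Si](C)(C)C(C)(C)C)[C@H]2C(=O)C(C#C)=CC[C@@](C)([C@@H]1C)[C@@H]23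
A4 | alternative 2 | furan with C12 methyl ether (C2 silyl ether) | CC(=O)O[C@@H]1C[C@@]23COC(=O)C2=C[C@H](O[Si](C)(C)C(C)(C)C)[C@H]2c4occc4[C@H](OC)C[C@@](C)([C@@H]1C)[C@@H]23
A5 | alternative 3 | C18 carboxylic acid with C5 methyl | CC(=O)O[C@@H]1C[C@@]2(C)C(C(=O)O)=CCC[C@@H]2[C@@](C)(CC(=O)OC)[C@@H]1C
A6 | alternative 3 | decalin 18,19-olide | CC(=O)O[C@@H]1C[C@@]23COC(=O)C2=CCC[C@@H]3[C@@](C)(CC(=O)OC)[C@@H]1C
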